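Locants used throughout: ring C1 (stereocentre)–C2–C3=C4(Me)–C5–C6–C7=C8(CO2H)–C9–C10–C11=C12(Me)–C13–C14; side chain on C1: C1'(Me)=C2'H–C3'H2–C4'H=C5'Me2. Open-chain intermediates keep these locants.

## Analysis of the target

The target is a C25 carbocycle with a 14-membered ring (C1–C14) and three endocyclic trisubstituted alkenes. C3=C4 is Z with a methyl on C4. C7=C8 carries the carboxyl on C8 trans to C6 (E by the sequence rules, with C6 and C9 cis). C11=C12 is E with a methyl on C12. C1 bears a (2E)-6-methylhepta-2,5-dien-2-yl side chain and is the only stereocentre (R). It is a tertiary allylic CH between two methylene groups, so no second centre can relay to it and no neighbouring heteroatom can direct its formation. The sensitive features are five trisubstituted alkenes (prone to electrophilic oxidation and acid-induced cyclisation), the doubly allylic C3', and a conjugated acid that does not survive dissolving-metal conditions. The difficulty lies in closing an all-carbon 14-membered ring at a site without functional groups while keeping three alkene geometries (one of them Z) and the lone stereocentre. The strategy rests on the C13–C14 bond, which joins the allylic terminus C13 of the E alkene C11=C12 to C14, the methylene next to C1. The unit C14–C1–C1'=C2' is what a Claisen rearrangement leaves behind if C14 carries a carboxyl. That carboxyl can be esterified with the C13 allylic alcohol, and a sulfonyl group on C14 then lets zerovalent palladium collapse the ester into the C13–C14 bond with decarboxylation.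

## Retrosynthetic reasoning

**C8 carboxyl.** The acid 38 is traced back through enal 37 and allylic alcohol 36 to silyl ether 35. A conjugated acid or ester on C8 would be reduced in the desulfonylation and would complicate the enolate chemistry earlier. The C8 carbon is therefore carried at the alcohol oxidation level and raised only at the end by two selective oxidations.

**C14–S bond.** 35 comes from sulfone 34 by reductive desulfonylation. The sulfone has done its work once the ring exists, and C14 is a plain secondary carbon with no alkene in allylic relation, so its removal cannot shift a double bond.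

**C13–C14 bond (key disconnection).** In 34 the C13–C14 bond is cut and an O–C(=O) unit is inserted between the two carbons, which gives the 16-membered α-sulfonyl lactone 33. This bond is chosen because C13 is an allylic terminus that zerovalent palladium can ionise, and C14 becomes a stabilised carbanion once the α-sulfonyl carboxylate decarboxylates. Ring formation is thereby split into an ordinary lactonisation and a contraction in which both reacting carbons already sit in one ring. The forward step must deliver attack at C13 rather than C11 and keep C11=C12 as E.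

**Lactone C–O bond and sulfur oxidation level.** 33 is traced to the α-phenylthio lactone 31 and then to hydroxy acid 29. Sulfur is oxidised after ring closure because a free α-sulfonyl acid would decarboxylate or form a ketene on carboxyl activation. The α-phenylthio acid is an ordinary, if hindered, partner for macrolactonisation.

**C1–C14 bond and the stereocentre.** 29 comes from acid 28 by release of the C13 hydroxyl. In 28 the C1–C14 bond is cut with shift of the alkene back to C1'=C1 and return of the oxygen to C2'. This leads to the (phenylthio)acetate 25 of the (S,E)-allylic alcohol 23 and to acid 24. The Ireland–Claisen rearrangement is used here because its chair transition state transfers the C2' configuration to C1, makes C1'=C2' as E, and installs C14 with both the carboxyl and the sulfur it needs.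

**C8 oxidation level and protecting groups.** 23 is traced through diol 22 to hydroxy ester 21. The two silyl ethers are chosen so that the C13 ether can be cleaved while the C8 ether stays.

**C1–C2 bond.** 21 is cut between C1 and C2 into allylic chloride 12 and alkynol 19. The skipped diene C1'=C1–C2–C3=C4 is the product pattern of an alkenyl–allyl coupling. Methylalumination of 19 sets the C1' methyl and the E geometry in the same operation, through alkenylalane 20. The carbinol stereocentre enters with a small, separately made fragment.

**C7=C8 bond.** 12 comes from alcohol 11 and acetate 10, and 10 is cut at C7=C8 into aldehyde 4 and phosphonate 9. This olefination joins the two larger achiral fragments and gives the ester trans to C6.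

**Fragments from simple materials.** Aldehyde 4 comes from neryl acetate 1 by way of epoxide 2. Compound 1 already contains C2–C7 and the Z alkene C3=C4, and its isopropylidene end is cleaved to give C7. Phosphonate 9 comes from 8 and bromide 7. Compound 7 derives through alcohol 6 from 5, whose E-selective allylic hydroxylation fixes C11=C12 and places the oxygen on C13. Alkynol 19 comes from epoxy chloride 18, epoxy alcohol 17, dienol 16 and enynol 15, the last assembled from 13 and 14. Asymmetric epoxidation of the allylic alcohol is the source of absolute configuration.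

## Alternatives that were turned down

**Alternative 1: B-alkyl Suzuki closure at C12–C13.**
- Disconnection and key step: the ring is cut between C12 and C13. The precursor A2 is an open chain with a vinyl group on C1 (C14=C13) and an (E)-alkenyl iodide at C12. Hydroboration of the vinyl group with a hindered dialkylborane and palladium-catalysed coupling of the new C13–boron bond with the iodide would give A1, the methyl ester of 38.
- For it: macrocyclising B-alkyl Suzuki couplings are an established reaction class, so this is stronger on precedent than the chosen contraction. The C8 ester can be carried throughout, so the endgame is a single saponification against five steps after the key step in the chosen route.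
- Against it: C1 must carry a vinyl group and the dienyl side chain, which no single stereoselective step delivers. A Claisen product would need reduction and elimination to become the vinyl group. A stereopure trisubstituted (E)-2-iodoalk-2-ene at C12 is harder to obtain than an allylic alcohol. The borane has to spare a conjugated ester, and the ring closes in a transmetalation that competes with protodeboronation and β-hydride loss.
- Comparison: the chosen route accepts a longer endgame in return for a precursor whose stereocentre, nucleophilic carbon and electrophilic terminus all come from one sigmatropic step and one esterification.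

**Alternative 2: sulfonyl carbanion alkylation at C9–C10.**
- Disconnection and key step: the ring is cut between C9 and C10. The precursor A4 has an allylic phenyl sulfone at C10 and a (Z)-2-(bromomethyl)enoate ending at C9. Deprotonation with a potassium amide base and intramolecular displacement of bromide would give A3.
- For it: closing large carbocycles by alkylating a sulfonyl carbanion is classical, so the ring-forming step is better precedented than the chosen one. The C8 ester is again carried through.
- Against it: a strong base at high dilution meets an electrophile that can react by direct displacement or by addition–elimination (with loss of the C7=C8 geometry). The allyl sulfone anion is ambident between C10 and C12. In A3 the sulfone is allylic and sits beside a conjugated ester, so its reductive removal risks alkene transposition and ester reduction. C1 has to be set by separate chemistry.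
- Comparison: in the chosen route the carbanion is formed only inside the ion pair with its electrophile, no external base is present, and the sulfone in 34 is not allylic.

**Alternative 3: Ireland–Claisen contraction of an 18-membered lactone.**
- Disconnection and key step: the C1–C14 bond is cut within the ring. The 18-membered lactone A6 (ester oxygen on C2', α-carbon C14) would be converted into its silyl ketene acetal A7, whose [3,3] shift forms C1–C14, closes the carbocycle and moves the alkene to C1'=C2', giving acid A5.
- For it: it is the most economical in concept, since one step sets C1 and closes the ring. Claisen contractions of macrolides are known, so its precedent is stronger than that of the chosen key step.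
- Against it: the configuration of C1, the geometry of C1'=C2' and the ring closure all depend on a transition state whose chair or boat shape is dictated by the conformation of an 18-membered ring. The lactone enolate carries no stabilising group and must be formed next to skipped dienes. A5 keeps a carboxyl on C14 that would need a radical decarboxylation close to several alkenes. The 18-membered lactone must be closed onto a hindered secondary allylic alcohol.
- Comparison: the chosen route uses the same sigmatropic logic in the open chain, where the chair transition state is reliable, and spends the carboxyl productively as the leaving group of the ring contraction.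

Key step: step 22

Remark on the chemistry: the C8 oxygen is carried as a tert-butyldiphenylsilyl ether so that the C13 tert-butyldimethylsilyl ether can be removed alone; sulfur is oxidised to the sulfone only after lactonisation; neryl acetate 1 is taken as the commercial form of nerol.

## Route

Step 1
Reactants: 1 neryl acetate [(2Z)-3,7-dimethylocta-2,6-dien-1-yl acetate]
Product: 2 (2Z)-5-(3,3-dimethyloxiran-2-yl)-3-methylpent-2-en-1-yl acetate (racemic at the epoxide carbon)
Conditions: mCPBA (1.0 equiv), NaHCO3, CH2Cl2, 0 °C
Reagents that add atoms: 3-chloroperbenzoic acid, OOC(=O)c1cccc(Cl)c1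
Why: Prilezhaev epoxidation; the isopropylidene alkene is the more electron-rich because the other alkene is deactivated by the allylic acetate, so one equivalent of peracid should react at the remote end.

Step 2
Reactants: 2 (2Z)-5-(3,3-dimethyloxiran-2-yl)-3-methylpent-2-en-1-yl acetate
Product: 4 (2Z)-3-methyl-6-oxohex-2-en-1-yl acetate, via diol 3 (not isolated)
Conditions: H5IO6, THF/H2O, 0 °C
Reagents that add atoms: none
Why: Acid-promoted epoxide hydrolysis and periodate glycol cleavage in one pot; acetone is lost, the aldehyde carbon becomes C7, and the allylic acetate and the Z alkene C3=C4 are untouched.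

Step 3
Reactants: 5 5-bromo-2-methylpent-2-ene
Product: 6 (2E)-5-bromo-2-methylpent-2-en-1-ol
Conditions: SeO2 (cat.), tBuOOH, CH2Cl2, 0 °C to rt
Reagents that add atoms: selenium dioxide, O=[Se]=O; tert-butyl hydroperoxide, CC(C)(C)OO
Why: Catalytic SeO2 allylic oxidation (ene reaction, then [2,3] shift) hydroxylates the methyl group trans to the chain, which fixes C11=C12 as E and puts the oxygen on C13; over-oxidised material is removed by chromatography.

Step 4
Reactants: 6 (2E)-5-bromo-2-methylpent-2-en-1-ol
Product: 7 {[(2E)-5-bromo-2-methylpent-2-en-1-yl]oxy}(tert-butyl)dimethylsilane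
Conditions: TBSCl, imidazole, CH2Cl2, 0 °C to rt
Reagents that add atoms: tert-butyldimethylsilyl chloride, CC(C)(C)[Si](C)(C)Cl
Why: Standard silylation of a primary alcohol; the neutral conditions avoid cyclisation or elimination of the bromo alcohol.

Step 5
Reactants: 7 {[(2E)-5-bromo-2-methylpent-2-en-1-yl]oxy}(tert-butyl)dimethylsilane; 8 triethyl phosphonoacetate
Product: 9 ethyl (5E)-7-[(tert-butyldimethylsilyl)oxy]-2-(diethoxyphosphoryl)-6-methylhept-5-enoate (racemic)
Conditions: NaH, 8 (2 equiv), NaI (cat.), DMF, 60 °C
Reagents that add atoms: none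
Why: C-alkylation of the sodium phosphonoacetate carbanion by the primary bromide (SN2, helped by in situ iodide exchange) forms C8–C9; the excess of 8 limits dialkylation and the weakly basic carbanion disfavours elimination.

Step 6
Reactants: 4 (2Z)-3-methyl-6-oxohex-2-en-1-yl acetate; 9 ethyl (5E)-7-[(tert-butyldimethylsilyl)oxy]-2-(diethoxyphosphoryl)-6-methylhept-5-enoate
Product: 10 ethyl (2E,6Z)-8-acetoxy-2-{(3E)-5-[(tert-butyldimethylsilyl)oxy]-4-methylpent-3-en-1-yl}-6-methylocta-2,6-dienoate
Conditions: NaH, THF, 0 °C to rt
Reagents that add atoms: none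
Why: Horner–Wadsworth–Emmons olefination forms C7=C8; with an unbranched aldehyde the reversible addition should favour the enoate with the ester trans to C6 (E), and the minor Z isomer is removed by chromatography.

Step 7
Reactants: 10 ethyl (2E,6Z)-8-acetoxy-2-{(3E)-5-[(tert-butyldimethylsilyl)oxy]-4-methylpent-3-en-1-yl}-6-methylocta-2,6-dienoate
Product: 11 ethyl (2E,6Z)-2-{(3E)-5-[(tert-butyldimethylsilyl)oxy]-4-methylpent-3-en-1-yl}-8-hydroxy-6-methylocta-2,6-dienoate
Conditions: K2CO3, EtOH, 0 °C to rt
Reagents that add atoms: none
Why: Base-catalysed transesterification removes the primary allylic acetate; ethanol as solvent leaves the conjugated ethyl ester unchanged and the silyl ether is stable.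

Step 8
Reactants: 11 ethyl (2E,6Z)-2-{(3E)-5-[(tert-butyldimethylsilyl)oxy]-4-methylpent-3-en-1-yl}-8-hydroxy-6-methylocta-2,6-dienoate
Product: 12 ethyl (2E,6Z)-2-{(3E)-5-[(tert-butyldimethylsilyl)oxy]-4-methylpent-3-en-1-yl}-8-chloro-6-methylocta-2,6-dienoate
Conditions: N-chlorosuccinimide, Me2S, CH2Cl2, −30 to 0 °C
Reagents that add atoms: N-chlorosuccinimide, O=C1CCC(=O)N1Cl
Why: Corey–Kim chlorination; chloride displaces the alkoxysulfonium group at the primary carbon C2 by SN2, without allylic transposition or loss of the Z geometry of C3=C4.

Step 9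
Reactants: 13 propargyl alcohol (prop-2-yn-1-ol); 14 prenyl bromide (1-bromo-3-methylbut-2-ene)
Product: 15 6-methylhept-5-en-2-yn-1-ol
Conditions: CuI (cat.), K2CO3, NaI, DMF, rt
Reagents that add atoms: none
Why: Copper-mediated coupling of the terminal alkyne (as its copper acetylide) with the allylic bromide at its primary carbon gives the skipped enyne; the free hydroxyl is tolerated.

Step 10
Reactants: 15 6-methylhept-5-en-2-yn-1-ol
Product: 16 (2E)-6-methylhepta-2,5-dien-1-ol
Conditions: LiAlH4, THF, 0 °C to reflux
Reagents that add atoms: none
Why: Hydroxyl-directed trans-hydroalumination of the propargylic alcohol and protonolysis give the E allylic alcohol; the isolated trisubstituted alkene is inert.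

Step 11
Reactants: 16 (2E)-6-methylhepta-2,5-dien-1-ol
Product: 17 [(2S,3S)-3-(3-methylbut-2-en-1-yl)oxiran-2-yl]methanol
Conditions: Ti(OiPr)4 (cat.), L-(+)-diethyl tartrate (cat.), tBuOOH, 4 Å molecular sieves, CH2Cl2, −20 °C
Reagents that add atoms: tert-butyl hydroperoxide, CC(C)(C)OO
Why: Sharpless asymmetric epoxidation; the titanium tartrate complex epoxidises only the allylic alcohol alkene, and the L-(+)-tartrate selects the face that gives the (2S,3S)-epoxide, whose C3 becomes C2'.

Step 12
Reactants: 17 [(2S,3S)-3-(3-methylbut-2-en-1-yl)oxiran-2-yl]methanol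
Product: 18 (2R,3S)-2-(chloromethyl)-3-(3-methylbut-2-en-1-yl)oxirane
Conditions: PPh3, CCl4, NaHCO3, reflux
Reagents that add atoms: carbon tetrachloride, ClC(Cl)(Cl)Cl
Why: Appel chlorination of the primary alcohol under neutral conditions; the epoxide and its two stereocentres are not involved (the C2 descriptor changes only through priorities).

Step 13
Reactants: 18 (2R,3S)-2-(chloromethyl)-3-(3-methylbut-2-en-1-yl)oxirane
Product: 19 (3S)-6-methylhept-5-en-1-yn-3-ol
Conditions: nBuLi (3 equiv), THF, −40 °C; aq. NH4Cl
Reagents that add atoms: none
Why: Base-induced double elimination of a 2,3-epoxy chloride (deprotonation at the chloromethyl carbon opens the epoxide, then loss of HCl gives the alkynide); the C–O bond at the carbinol carbon is never broken, so the S configuration is carried over.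

Step 14
Reactants: 19 (3S)-6-methylhept-5-en-1-yn-3-ol; 12 ethyl (2E,6Z)-2-{(3E)-5-[(tert-butyldimethylsilyl)oxy]-4-methylpent-3-en-1-yl}-8-chloro-6-methylocta-2,6-dienoate
Product: 21 ethyl (2E,6Z,9E,11S)-2-{(3E)-5-[(tert-butyldimethylsilyl)oxy]-4-methylpent-3-en-1-yl}-11-hydroxy-6,10,14-trimethylpentadeca-2,6,9,13-tetraenoate, via alkenylalane 20 (not isolated)
Conditions: Me3Al (3 equiv), Cp2ZrCl2 (0.3 equiv), ClCH2CH2Cl, 0 °C to rt; volatiles removed; then 12, Pd(PPh3)4 (5 mol %), THF, rt
Reagents that add atoms: trimethylaluminium, C[Al](C)C
Why: Negishi zirconium-catalysed syn-methylalumination of the terminal alkyne puts the methyl on C1' and aluminium on C1 (E), and palladium-catalysed alkenyl–allyl coupling then forms C1–C2 with retention at the alkenyl carbon. The 3,3-disubstituted allylpalladium unit cannot exchange its ends without bonding at the tertiary carbon, so C3=C4 should stay Z and coupling should occur at the CH2 terminus; the ester and silyl ether are inert to the alane at rt.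

Step 15
Reactants: 21 ethyl (2E,6Z,9E,11S)-2-{(3E)-5-[(tert-butyldimethylsilyl)oxy]-4-methylpent-3-en-1-yl}-11-hydroxy-6,10,14-trimethylpentadeca-2,6,9,13-tetraenoate
Product: 22 (2E,6Z,9E,11S)-2-{(3E)-5-[(tert-butyldimethylsilyl)oxy]-4-methylpent-3-en-1-yl}-6,10,14-trimethylpentadeca-2,6,9,13-tetraene-1,11-diol
Conditions: iBu2AlH (4 equiv), CH2Cl2, −78 °C; Rochelle salt
Reagents that add atoms: none
Why: 1,2-Reduction of the conjugated ester to the C8 hydroxymethyl group; the free secondary hydroxyl only consumes one hydride equivalent.

Step 16
Reactants: 22 (2E,6Z,9E,11S)-2-{(3E)-5-[(tert-butyldimethylsilyl)oxy]-4-methylpent-3-en-1-yl}-6,10,14-trimethylpentadeca-2,6,9,13-tetraene-1,11-diol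
Product: 23 (S,E)-allylic alcohol: diol 22 with the primary C8 hydroxymethyl oxygen as its tert-butyldiphenylsilyl ether and the C2' hydroxyl free
Conditions: TBDPSCl (1.05 equiv), imidazole, CH2Cl2, 0 °C
Reagents that add atoms: tert-butyldiphenylsilyl chloride, CC(C)(C)[Si](Cl)(c1ccccc1)c1ccccc1
Why: The bulky silyl chloride reacts with the primary allylic alcohol much faster than with the secondary alcohol flanked by C1' and C3'.

Step 17
Reactants: 23 (S,E)-allylic alcohol with C8 CH2OTBDPS and C13 OTBS; 24 (phenylthio)acetic acid
Product: 25 (phenylthio)acetate ester of 23 at the C2' oxygen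
Conditions: DCC, DMAP (cat.), CH2Cl2, 0 °C to rt
Reagents that add atoms: none
Why: Steglich esterification; O-acylation under neutral conditions leaves the C2'–O bond and hence the S configuration intact.

Step 18
Reactants: 25 (phenylthio)acetate ester of 23
Product: 28 (3R,4E)-3-[(2Z,6E,10E)-12-[(tert-butyldimethylsilyl)oxy]-7-{[(tert-butyldiphenylsilyl)oxy]methyl}-3,11-dimethyldodeca-2,6,10-trien-1-yl]-4,8-dimethyl-2-(phenylsulfanyl)nona-4,7-dienoic acid (C14 epimers), via silyl ketene acetal 26 (not isolated), via trimethylsilyl ester 27 (not isolated)
Conditions: LiN(SiMe3)2, Me3SiCl, Et3N, THF, −78 °C to rt; aq. NH4Cl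
Reagents that add atoms: none
Why: Ireland–Claisen rearrangement; the [3,3] shift through a chair transition state with the prenyl group on C2' equatorial forms C1–C14 on the face from which the C2'–O bond departs, so the (S)-carbinol with the E alkene gives (R)-C1 and C1'=C2' as E. The phenylthio group makes enolisation easy enough that the skipped diene is not deprotonated, and the C14 configuration does not matter.

Step 19
Reactants: 28 C14-phenylthio acid with C13 OTBS and C8 CH2OTBDPS
Product: 29 hydroxy acid: 28 with the C13 hydroxyl free
Conditions: HF·pyridine, pyridine, THF, 0 °C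
Reagents that add atoms: none
Why: Buffered acidic fluoride removes the primary tert-butyldimethylsilyl ether much faster than the tert-butyldiphenylsilyl ether.

Step 20
Reactants: 29 hydroxy acid
Product: 31 16-membered lactone (C14 carboxyl esterified by the C13 oxygen; phenylthio on C14; C8 CH2OTBDPS; R at C1), via mixed anhydride 30 (not isolated)
Conditions: 2,4,6-trichlorobenzoyl chloride, Et3N, THF, rt; then slow addition to DMAP, toluene, 80 °C (about 1 mM)
Reagents that add atoms: none
Why: Yamaguchi macrolactonisation; the acylpyridinium formed from the mixed anhydride is trapped by the unhindered primary allylic alcohol, and high dilution favours the 16-membered ring over oligomers.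

Step 21
Reactants: 31 16-membered α-phenylthio lactone
Product: 33 16-membered α-phenylsulfonyl lactone (C14 epimers), via sulfoxide 32 (not isolated)
Conditions: (NH4)6Mo7O24·4H2O (cat.), 30% H2O2, EtOH/THF, 0 °C to rt
Reagents that add atoms: hydrogen peroxide, OO
Why: Peroxomolybdate oxidises sulfur through the sulfoxide to the sulfone much faster than it epoxidises unactivated trisubstituted alkenes; done on the lactone, the oxidation never produces a free α-sulfonyl acid.

Step 22
Reactants: 33 16-membered α-phenylsulfonyl lactone
Product: 34 14-membered carbocycle with phenylsulfonyl on C14 and CH2OTBDPS on C8 (C14 epimers)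
Conditions: Pd(PPh3)4 (10 mol %), degassed toluene (about 2 mM), 90 °C
Reagents that add atoms: none
Why: Proposed new method: oxidative addition of zerovalent palladium to the C13–O bond of 33 opens the lactone to a π-allylpalladium cation spanning C11–C13 that stays ion-paired with the α-sulfonyl carboxylate on the same chain; loss of CO2 at 90 °C gives the C14 sulfonyl carbanion, which attacks the allyl terminus and releases the catalyst. The closest known reaction types are the Pd(PPh3)4-catalysed decarboxylative allylation of open-chain allyl α-sulfonylacetates and the macrocyclising allylic alkylation of sulfonyl-stabilised carbanions; new here is that the allyl ester is a macrolactone, so the same events contract a ring. The 14-membered ring closes by C–C bond formation between C14 and the primary terminus C13, a contraction from 16 to 14 members in which the reacting ends are never separated, so no external base and no slow addition of a carbanion are needed; dilution serves only to suppress proton transfer and allyl exchange between molecules. If C-allylation at C14 comes before decarboxylation, the carboxyl group is lost afterwards at the same temperature and the same product results. The only new stereocentre is C14; it is uncontrolled and is erased in step 23, while C1 is remote from the reacting atoms and untouched. The step needs attack at C13 rather than at C11 (which would give a 12-membered ring with an isopropenyl branch); the soft, bulky sulfonyl carbanion and the methyl group on C12 direct it to the unhindered CH2 terminus. It also needs C11=C12 to stay E; ionisation of the E ester gives the allyl isomer with the C10 chain syn to the C12 methyl, and this isomer should remain the main one even if the allyl faces interconvert.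

Step 23
Reactants: 34 14-membered C14 sulfone
Product: 35 14-membered carbocycle with C14 as CH2 and CH2OTBDPS on C8
Conditions: Mg turnings (excess), MeOH/THF, rt to 50 °C
Reagents that add atoms: none
Why: Reductive desulfonylation by electron transfer from magnesium in methanol cleaves the C14–S bond and protonates the carbanion; C14 is not allylic, so no alkene can shift, and the silyl ether and isolated alkenes are inert.

Step 24
Reactants: 35 C8 silyl ether
Product: 36 allylic alcohol (C8 CH2OH)
Conditions: Bu4NF, THF, rt
Reagents that add atoms: none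
Why: Fluoride-induced cleavage of the silyl ether; nothing else in the hydrocarbon skeleton reacts.

Step 25
Reactants: 36 allylic alcohol
Product: 37 enal (C8 CHO)
Conditions: MnO2 (excess), CH2Cl2, rt
Reagents that add atoms: none
Why: Selective oxidation of the allylic alcohol on the MnO2 surface; the enal keeps the geometry with the formyl group trans to C6, which is also the more stable one.

Step 26
Reactants: 37 enal
Product: 38 target acid CNP0112585.1
Conditions: NaClO2, NaH2PO4, 2-methylbut-2-ene, tBuOH/H2O, 0 °C to rt
Reagents that add atoms: sodium chlorite, [Na+].[O-]Cl=O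
Why: Pinnick oxidation of the conjugated aldehyde to the acid; the alkene scavenger traps hypochlorous acid and protects the five trisubstituted alkenes.

## Compound list

1 | neryl acetate, (2Z)-3,7-dimethylocta-2,6-dien-1-yl acetate | CC(=O)OC/C=C(/C)CCC=C(C)C | starting material
2 | (2Z)-5-(3,3-dimethyloxiran-2-yl)-3-methylpent-2-en-1-yl acetate | CC(=O)OC/C=C(/C)CCC1OC1(C)C | intermediate
3 | (2Z)-6,7-dihydroxy-3,7-dimethyloct-2-en-1-yl acetate (diol, formed in the flask) | CC(=O)OC/C=C(/C)CCC(O)C(C)(C)O | intermediate
4 | (2Z)-3-methyl-6-oxohex-2-en-1-yl acetate | CC(=O)OC/C=C(/C)CCC=O | intermediate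
5 | 5-bromo-2-methylpent-2-ene | CC(C)=CCCBr | starting material
6 | (2E)-5-bromo-2-methylpent-2-en-1-ol | OC/C(C)=C/CCBr | intermediate
7 | {[(2E)-5-bromo-2-methylpent-2-en-1-yl]oxy}(tert-butyl)dimethylsilane | BrCC/C=C(\C)CO[Si](C)(C)C(C)(C)C | intermediate
8 | triethyl phosphonoacetate | CCOC(=O)CP(=O)(OCC)OCC | starting material
9 | ethyl (5E)-7-[(tert-butyldimethylsilyl)oxy]-2-(diethoxyphosphoryl)-6-methylhept-5-enoate | CCOC(=O)C(CC/C=C(\C)CO[Si](C)(C)C(C)(C)C)P(=O)(OCC)OCC | intermediate
10 | ethyl (2E,6Z)-8-acetoxy-2-{(3E)-5-[(tert-butyldimethylsilyl)oxy]-4-methylpent-3-en-1-yl}-6-methylocta-2,6-dienoate | CC(=O)OC/C=C(/C)CC/C=C(/C(=O)OCC)CC/C=C(\C)CO[Si](C)(C)C(C)(C)C | intermediate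
11 | ethyl (2E,6Z)-2-{(3E)-5-[(tert-butyldimethylsilyl)oxy]-4-methylpent-3-en-1-yl}-8-hydroxy-6-methylocta-2,6-dienoate | OC/C=C(/C)CC/C=C(/C(=O)OCC)CC/C=C(\C)CO[Si](C)(C)C(C)(C)C | intermediate
12 | ethyl (2E,6Z)-2-{(3E)-5-[(tert-butyldimethylsilyl)oxy]-4-methylpent-3-en-1-yl}-8-chloro-6-methylocta-2,6-dienoate | ClC/C=C(/C)CC/C=C(/C(=O)OCC)CC/C=C(\C)CO[Si](C)(C)C(C)(C)C | intermediate
13 | propargyl alcohol | OCC#C | starting material
14 | prenyl bromide | CC(C)=CCBr | starting material
15 | 6-methylhept-5-en-2-yn-1-ol | CC(C)=CCC#CCO | intermediate
16 | (2E)-6-methylhepta-2,5-dien-1-ol | CC(C)=CC/C=C/CO | intermediate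
17 | [(2S,3S)-3-(3-methylbut-2-en-1-yl)oxiran-2-yl]methanol | OC[C@@H]1O[C@H]1CC=C(C)C | intermediate
18 | (2R,3S)-2-(chloromethyl)-3-(3-methylbut-2-en-1-yl)oxirane | ClC[C@@H]1O[C@H]1CC=C(C)C | intermediate
19 | (3S)-6-methylhept-5-en-1-yn-3-ol | CC(C)=CC[C@H](O)C#C | intermediate
20 | dimethyl[(1E,3S)-3-(dimethylalumanyloxy)-2,6-dimethylhepta-1,5-dien-1-yl]alumane (alkenylalane, formed in the flask) | C[Al](C)/C=C(\C)[C@@H](O[Al](C)C)CC=C(C)C | intermediate
21 | ethyl (2E,6Z,9E,11S)-2-{(3E)-5-[(tert-butyldimethylsilyl)oxy]-4-methylpent-3-en-1-yl}-11-hydroxy-6,10,14-trimethylpentadeca-2,6,9,13-tetraenoate | CC(C)=CC[C@H](O)/C(C)=C/C/C=C(/C)CC/C=C(/C(=O)OCC)CC/C=C(\C)CO[Si](C)(C)C(C)(C)C | intermediate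
22 | (2E,6Z,9E,11S)-2-{(3E)-5-[(tert-butyldimethylsilyl)oxy]-4-methylpent-3-en-1-yl}-6,10,14-trimethylpentadeca-2,6,9,13-tetraene-1,11-diol | CC(C)=CC[C@H](O)/C(C)=C/C/C=C(/C)CC/C=C(/CO)CC/C=C(\C)CO[Si](C)(C)C(C)(C)C | intermediate
23 | (S,E)-allylic alcohol: 22 with the C8 hydroxymethyl oxygen as tert-butyldiphenylsilyl ether | CC(C)=CC[C@H](O)/C(C)=C/C/C=C(/C)CC/C=C(/CO[Si](c1ccccc1)(c1ccccc1)C(C)(C)C)CC/C=C(\C)CO[Si](C)(C)C(C)(C)C | intermediate
24 | (phenylthio)acetic acid | OC(=O)CSc1ccccc1 | starting material
25 | (phenylthio)acetate of 23 at the C2' oxygen | CC(C)=CC[C@H](OC(=O)CSc1ccccc1)/C(C)=C/C/C=C(/C)CC/C=C(/CO[Si](c1ccccc1)(c1ccccc1)C(C)(C)C)CC/C=C(\C)CO[Si](C)(C)C(C)(C)C | intermediate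
26 | O-trimethylsilyl ketene acetal of 25 (formed in the flask) | CC(C)=CC[C@H](OC(O[Si](C)(C)C)=CSc1ccccc1)/C(C)=C/C/C=C(/C)CC/C=C(/CO[Si](c1ccccc1)(c1ccccc1)C(C)(C)C)CC/C=C(\C)CO[Si](C)(C)C(C)(C)C | intermediate
27 | trimethylsilyl ester of 28 (formed in the flask) | CC(C)=CC/C=C(\C)[C@@H](C/C=C(/C)CC/C=C(/CO[Si](c1ccccc1)(c1ccccc1)C(C)(C)C)CC/C=C(\C)CO[Si](C)(C)C(C)(C)C)C(Sc1ccccc1)C(=O)O[Si](C)(C)C | intermediate
28 | (3R,4E)-3-[(2Z,6E,10E)-12-[(tert-butyldimethylsilyl)oxy]-7-{[(tert-butyldiphenylsilyl)oxy]methyl}-3,11-dimethyldodeca-2,6,10-trien-1-yl]-4,8-dimethyl-2-(phenylsulfanyl)nona-4,7-dienoic acid | CC(C)=CC/C=C(\C)[C@@H](C/C=C(/C)CC/C=C(/CO[Si](c1ccccc1)(c1ccccc1)C(C)(C)C)CC/C=C(\C)CO[Si](C)(C)C(C)(C)C)C(Sc1ccccc1)C(=O)O | intermediate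
29 | hydroxy acid: 28 with the C13 hydroxyl free | CC(C)=CC/C=C(\C)[C@@H](C/C=C(/C)CC/C=C(/CO[Si](c1ccccc1)(c1ccccc1)C(C)(C)C)CC/C=C(\C)CO)C(Sc1ccccc1)C(=O)O | intermediate
30 | mixed anhydride of 29 with 2,4,6-trichlorobenzoic acid (formed in the flask) | CC(C)=CC/C=C(\C)[C@@H](C/C=C(/C)CC/C=C(/CO[Si](c1ccccc1)(c1ccccc1)C(C)(C)C)CC/C=C(\C)CO)C(Sc1ccccc1)C(=O)OC(=O)c1c(Cl)cc(Cl)cc1Cl | intermediate
31 | 16-membered lactone, phenylthio on C14, CH2OTBDPS on C8, R at C1 | CC(C)=CC/C=C(\C)[C@H]1C/C=C(/C)CC/C=C(/CO[Si](c2ccccc2)(c2ccccc2)C(C)(C)C)CC/C=C(\C)COC(=O)C1Sc1ccccc1 | intermediate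
32 | 16-membered lactone, phenylsulfinyl on C14 (formed in the flask) | CC(C)=CC/C=C(\C)[C@H]1C/C=C(/C)CC/C=C(/CO[Si](c2ccccc2)(c2ccccc2)C(C)(C)C)CC/C=C(\C)COC(=O)C1S(=O)c1ccccc1 | intermediate
33 | 16-membered lactone, phenylsulfonyl on C14 (precursor of the key step) | CC(C)=CC/C=C(\C)[C@H]1C/C=C(/C)CC/C=C(/CO[Si](c2ccccc2)(c2ccccc2)C(C)(C)C)CC/C=C(\C)COC(=O)C1S(=O)(=O)c1ccccc1 | intermediate
34 | 14-membered carbocycle, phenylsulfonyl on C14, CH2OTBDPS on C8 (product of the key step) | CC(C)=CC/C=C(\C)[C@H]1C/C=C(/C)CC/C=C(/CO[Si](c2ccccc2)(c2ccccc2)C(C)(C)C)CC/C=C(\C)CC1S(=O)(=O)c1ccccc1 | intermediate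
35 | 14-membered carbocycle, C14 as CH2, CH2OTBDPS on C8 | CC(C)=CC/C=C(\C)[C@H]1C/C=C(/C)CC/C=C(/CO[Si](c2ccccc2)(c2ccccc2)C(C)(C)C)CC/C=C(\C)CC1 | intermediate
36 | 14-membered allylic alcohol (C8 CH2OH) | CC(C)=CC/C=C(\C)[C@H]1C/C=C(/C)CC/C=C(/CO)CC/C=C(\C)CC1 | intermediate
37 | 14-membered enal (C8 CHO) | CC(C)=CC/C=C(\C)[C@H]1C/C=C(/C)CC/C=C(/C=O)CC/C=C(\C)CC1 | intermediate
38 | CNP0112585.1, the (R)-configured 14-membered trienoic acid | CC(C)=CC/C=C(\C)[C@H]1C/C=C(/C)CC/C=C(/C(=O)O)CC/C=C(\C)CC1 | target

## Step count and least certain steps

Total: 26 steps. Longest linear sequence: 19 steps (5 → 6 → 7 → 9 → 10 → 11 → 12 → 21 → 22 → 23 → 25 → 28 → 29 → 31 → 33 → 34 → 35 → 36 → 37 → 38; steps 3–8 and 14–26).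

**Step 22 (key step, proposed new method).** The likely failure is that the C14 carbanion is protonated by the acidic C14–H of unreacted lactone, so that allylation becomes intermolecular and oligomers form. The allylpalladium unit may also lose a β-hydrogen to give an open-chain 1,3-diene, or decarboxylation may be slow enough for the catalyst to decompose. Partial loss of the E geometry through face exchange of the allyl unit is a lesser risk. Fallback by known chemistry, from 33 back to 34: saponify the lactone with LiOH in THF/H2O and warm the α-sulfonyl acid until it decarboxylates, giving the open-chain hydroxy sulfone F1. Convert the C13 allylic alcohol into the allylic bromide F2 with CBr4 and PPh3. Add F2 slowly to LiN(iPr)2 in THF at −78 to 0 °C under high dilution, so that the C14 sulfonyl carbanion displaces bromide at C13 and closes the 14-membered ring to 34. This is the classical intramolecular alkylation of a sulfonyl carbanion by an allylic halide.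

**Step 14.** Methylalumination of the aluminium alkoxide of 19 may be slow or incomplete. Methyl may transfer in place of the alkenyl group, or the allyl unit may isomerise with erosion of the Z geometry at C3=C4. Fallback, from 19 back to 21: run the same methylalumination but quench with I2 to isolate the vinyl iodide F3, and protect it with Et3SiCl and imidazole as the triethylsilyl ether F4. After iodine–lithium exchange with tBuLi and transmetalation with ZnCl2, Pd(PPh3)4 couples the alkenyl unit with chloride 12 to give the silyl ether F5. Mild acid (pyridinium tosylate, EtOH, 0 °C) removes the triethylsilyl group in the presence of the primary tert-butyldimethylsilyl ether and returns 21.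

**Step 6.** The α-branched phosphonate may give insufficient E selectivity, and the isomers may be hard to separate. Fallback, from 4 and 7 back to 10: Wittig reaction of 4 with Ph3P=C(Br)CO2Et gives the (Z)-2-bromoenoate F6, with bromine on the side where C9 must go. Bromide 7 is converted with NaI in acetone into iodide F7 and with zinc dust into the alkylzinc iodide F8. Pd(PPh3)4-catalysed coupling of F6 with F8 replaces bromine by C9 with retention of alkene geometry and gives 10.

**Step 18.** The ester enolate may eliminate the allylic alkoxide before silylation, the [3,3] shift may be incomplete, or chirality transfer may leak through a transition state with the C2' substituent axial. Fallback, from 23 back to 28: Johnson orthoester Claisen rearrangement of 23 with MeC(OEt)3 and catalytic propionic acid at 135 °C gives the ethyl ester F9 with the same sense of chirality transfer. Deprotonation with LiN(iPr)2 and sulfenylation with PhSSPh gives the α-phenylthio ester F10, and LiOH hydrolysis returns 28.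

**Step 20.** The hindered α-branched acyl derivative may react slowly, so that oligomerisation competes with ring closure. Fallback, from 29 directly to 31: Mitsunobu macrolactonisation (PPh3, diisopropyl azodicarboxylate, toluene, high dilution) activates the unhindered primary C13 alcohol in place of the acid, and the carboxylate closes the ring by SN2 displacement. No new compound arises on this path.

## Further compounds

F1 | step 22 | open-chain hydroxy sulfone: C14H2SO2Ph, C13 OH, C8 CH2OTBDPS | CC(C)=CC/C=C(\C)[C@@H](C/C=C(/C)CC/C=C(/CO[Si](c1ccccc1)(c1ccccc1)C(C)(C)C)CC/C=C(\C)CO)CS(=O)(=O)c1ccccc1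
F2 | step 22 | open-chain allylic bromide sulfone: C14H2SO2Ph, C13 Br | CC(C)=CC/C=C(\C)[C@@H](C/C=C(/C)CC/C=C(/CO[Si](c1ccccc1)(c1ccccc1)C(C)(C)C)CC/C=C(\C)CBr)CS(=O)(=O)c1ccccc1
F3 | step 14 | (1E,3S)-1-iodo-2,6-dimethylhepta-1,5-dien-3-ol | I/C=C(\C)[C@@H](O)CC=C(C)C
F4 | step 14 | triethylsilyl ether of F3 | I/C=C(\C)[C@@H](O[Si](CC)(CC)CC)CC=C(C)C
F5 | step 14 | triethylsilyl ether of 21 | CC(C)=CC[C@H](O[Si](CC)(CC)CC)/C(C)=C/C/C=C(/C)CC/C=C(/C(=O)OCC)CC/C=C(\C)CO[Si](C)(C)C(C)(C)C
F6 | step 6 | ethyl (2Z,6Z)-8-acetoxy-2-bromo-6-methylocta-2,6-dienoate | CC(=O)OC/C=C(/C)CC/C=C(\Br)C(=O)OCC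
F7 | step 6 | tert-butyl{[(2E)-5-iodo-2-methylpent-2-en-1-yl]oxy}dimethylsilane | ICC/C=C(\C)CO[Si](C)(C)C(C)(C)C
F8 | step 6 | {(3E)-5-[(tert-butyldimethylsilyl)oxy]-4-methylpent-3-en-1-yl}zinc iodide | I[Zn]CC/C=C(\C)CO[Si](C)(C)C(C)(C)C
F9 | step 18 | ethyl ester from the orthoester Claisen rearrangement (C14 as CH2CO2Et) | CC(C)=CC/C=C(\C)[C@@H](C/C=C(/C)CC/C=C(/CO[Si](c1ccccc1)(c1ccccc1)C(C)(C)C)CC/C=C(\C)CO[Si](C)(C)C(C)(C)C)CC(=O)OCC
F10 | step 18 | ethyl ester of 28 | CC(C)=CC/C=C(\C)[C@@H](C/C=C(/C)CC/C=C(/CO[Si](c1ccccc1)(c1ccccc1)C(C)(C)C)CC/C=C(\C)CO[Si](C)(C)C(C)(C)C)C(Sc1ccccc1)C(=O)OCC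
F0 | step 20 | none | none
A1 | alternative 1 | methyl ester of 38 | CC(C)=CC/C=C(\C)[C@H]1C/C=C(/C)CC/C=C(/C(=O)OC)CC/C=C(\C)CC1
A2 | alternative 1 | open-chain methyl ester with a vinyl group on C1 and an (E)-alkenyl iodide at C12 | CC(C)=CC/C=C(\C)[C@H](C=C)C/C=C(/C)CC/C=C(/C(=O)OC)CC/C=C(\C)I
A3 | alternative 2 | 14-membered methyl ester with phenylsulfonyl on C10 | CC(C)=CC/C=C(\C)[C@H]1C/C=C(/C)CC/C=C(/C(=O)OC)CC(S(=O)(=O)c2ccccc2)/C=C(\C)CC1
A4 | alternative 2 | open-chain C10 allylic sulfone with a (Z)-2-(bromomethyl)enoate ending at C9 | BrC/C(C(=O)OC)=C\CC/C(C)=C\C[C@@H](CC/C(C)=C/CS(=O)(=O)c1ccccc1)/C(C)=C/CC=C(C)C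
A5 | alternative 3 | 14-membered carbocycle with a carboxyl on C14 and CH2OTBS on C8 | CC(C)=CC/C=C(\C)[C@H]1C/C=C(/C)CC/C=C(/CO[Si](C)(C)C(C)(C)C)CC/C=C(\C)CC1C(=O)O
A6 | alternative 3 | 18-membered lactone with the ester oxygen on C2' and the α-carbon C14 | C/C1=C\C/C=C(/C)CC/C=C(/CO[Si](C)(C)C(C)(C)C)CC/C=C(\C)CCC(=O)O[C@H]1CC=C(C)C
A7 | alternative 3 | O-trimethylsilyl ketene acetal of A6 | C/C1=C\C/C=C(/C)CC/C=C(/CO[Si](C)(C)C(C)(C)C)CC/C=C(\C)CC=C(O[Si](C)(C)C)O[C@H]1CC=C(C)C
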